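**Retrosynthetic overview**

1. Isochromene numbering is used: O2, C1=C8a, C3(Me), C4, C4a=C5, C6=O, C7(Me)(O-acyl), C8=O; ring A is the carbocycle, ring B the pyran. The last disconnection is the C7–O ester (linoleoyl chloride onto the tertiary C7 alcohol).
2. Enabling feature: ring A is a cyclohex-4-ene-1,3-dione whose carbonyl carbon C6 lies between the enolizable α-ketol carbon C7 and the alkene carbon C5, and C8a is the α-carbon of the vinylogous ester O2–C1=C8a–C8=O of ring B. C6 is therefore excised as CO, and C6–C7, C5–C6 and C4a–C8a are cut in one carbonylative palladium cascade (alkenyl iodide at C8a, alkyne C4a≡C5, ketone enolate at C7).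
3. This leaves an acyclic α-iodo-β-alkoxy enone in which O2 on C1 holds the homopropargyl arm cis to C8a, so that C4a is reached by a 6-exo-dig insertion. It comes from oxa-Michael addition of (R)-pent-4-yn-2-ol (source of C3) to a lactate-derived ynone, followed by α-iodination.
4. Stereochemistry: C3 comes from the chiral pool. C7 is erased to a planar enolate and re-set by the chiral ligand in the key step (stereoconvergent), so the lactate configuration is immaterial.
5. Ring order: ring B, then ring A, both closed in the key step.

Key step: step 6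

Assumption: the sense of induction of the bisphosphine in step 6 cannot be predicted, so the enantiomer of DTBM-SEGPHOS that gives the 7R epimer is used, as judged from a first run; ethyl (S)-lactate is chosen only so that intermediates 3 to 11 are single compounds.

**Route**

Step 1
Reactants: 1 ethyl (S)-lactate; 2 chlorotriethylsilane
Product: 3 ethyl (2S)-2-[(triethylsilyl)oxy]propanoate
Conditions: imidazole, CH2Cl2, 0 °C to rt
Reagents that add atoms: chlorotriethylsilane (2), CC[Si](Cl)(CC)CC
Why: Standard silyl ether formation on a secondary alcohol, which leaves the stereocenter untouched.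

Step 2
Reactants: 3 ethyl (2S)-2-[(triethylsilyl)oxy]propanoate; 4 N,O-dimethylhydroxylamine hydrochloride
Product: 5 (2S)-N-methoxy-N-methyl-2-[(triethylsilyl)oxy]propanamide
Conditions: i-PrMgCl (3 equiv), THF, −20 to 0 °C
Reagents that add atoms: N,O-dimethylhydroxylamine hydrochloride (4), CNOC.Cl
Why: Weinreb amide formation by aminolysis of the ester with the chloromagnesium amide made in the flask, a reaction that should stop cleanly at the amide.

Step 3
Reactants: 5 (2S)-N-methoxy-N-methyl-2-[(triethylsilyl)oxy]propanamide; 6 ethynylmagnesium bromide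
Product: 7 (4S)-4-[(triethylsilyl)oxy]pent-1-yn-3-one
Conditions: THF, 0 °C; inverse quench into cold 1 M aqueous HCl
Reagents that add atoms: ethynylmagnesium bromide (6), C#C[Mg]Br
Why: Weinreb ketone synthesis, in which the chelated tetrahedral intermediate prevents over-addition and the acidic inverse quench keeps the released hydroxylamine from adding to the terminal ynone.

Step 4
Reactants: 7 (4S)-4-[(triethylsilyl)oxy]pent-1-yn-3-one; 8 (R)-pent-4-yn-2-ol
Product: 9 (1E,4S)-1-[(2R)-pent-4-yn-2-yloxy]-4-[(triethylsilyl)oxy]pent-1-en-3-one
Conditions: DABCO (10 mol %), CH2Cl2, 0 °C to rt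
Reagents that add atoms: (R)-pent-4-yn-2-ol (8), C[C@@H](O)CC#C
Why: Amine-catalysed oxa-Michael addition of an alcohol to a terminal ynone, which should give the (E)-β-alkoxy enone with O2 trans to the carbonyl; the C3 stereocenter is carried in unchanged from 8.

Step 5
Reactants: 9 (1E,4S)-1-[(2R)-pent-4-yn-2-yloxy]-4-[(triethylsilyl)oxy]pent-1-en-3-one; 10 N-iodosuccinimide
Product: 11 (1Z,4S)-2-iodo-1-[(2R)-pent-4-yn-2-yloxy]-4-[(triethylsilyl)oxy]pent-1-en-3-one
Conditions: N-iodosuccinimide (1.1 equiv), CH2Cl2, 0 °C to rt, dark
Reagents that add atoms: N-iodosuccinimide (10), O=C1CCC(=O)N1I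
Why: Electrophilic α-iodination of a vinylogous ester at its nucleophilic α-carbon followed by loss of the α-proton, which should keep O2 trans to the carbonyl and hence cis to iodine, while the terminal alkyne is not iodinated in the absence of silver or base.

Step 6
Reactants: 11 (1Z,4S)-2-iodo-1-[(2R)-pent-4-yn-2-yloxy]-4-[(triethylsilyl)oxy]pent-1-en-3-one; 12 carbon monoxide
Product: 15 (3R,7R)-3,7-dimethyl-7-[(triethylsilyl)oxy]-3,4-dihydroisochromene-6,8(7H)-dione, via alkenylpalladium iodide 13 (not isolated), via acylpalladium iodide 14 (not isolated)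
Conditions: Pd2(dba)3 (2.5 mol %), DTBM-SEGPHOS (6 mol %, enantiomer matched to the required C7 configuration), Cs2CO3 (2 equiv), CO (about 1.5 equiv, released slowly from a second chamber), 1,4-dioxane, 70 °C
Reagents that add atoms: carbon monoxide (12), [C-]#[O+]
Why: Proposed new method: zerovalent palladium inserts into the C8a–I bond, the alkenylpalladium adds syn across the tethered terminal alkyne to give 13 (forms C4a–C8a, palladium on C5 cis to C8a), CO inserts to give the acylpalladium 14, and the carbonate-generated enolate of the C8 ketone, which can only form toward C7 because C8a is fully substituted, is acylated at carbon by reductive elimination from a seven-membered palladacycle (forms C6–C7). The closest known reaction types are the cyclic carbopalladation–carbonylation–nucleophile capture cascades of 2-iodoaryl homopropargyl ethers, the palladium-catalysed carbonylative α-arylation of ketones to 1,3-diketones and the enantioselective α-arylation of α-branched ketones; what has not been shown is their merger with an acylation that creates a ligand-controlled quaternary carbon. Ring B closes by 6-exo-dig carbopalladation and ring A by 6-exo-trig C-acylation of the enolate at the acyl carbon. C7 is the only new stereocenter: it is built from a planar enolate, so both C7 epimers of 11 converge, and its configuration should be set by the chiral bisphosphine on palladium in the C–C bond-forming reductive elimination, the remote C3 center from 8 being a spectator. The step needs alkyne insertion before CO insertion (secured by the O2 tether that holds the alkyne cis to C8a on the vinylogous ester and by a CO-starved atmosphere), C- over O-acylation (inner-sphere reductive elimination from the C-bound palladium enolate, as in carbonylative α-arylation) and one enolate face (ligand).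

Step 7
Reactants: 15 (3R,7R)-3,7-dimethyl-7-[(triethylsilyl)oxy]-3,4-dihydroisochromene-6,8(7H)-dione
Product: 16 (3R,7R)-7-hydroxy-3,7-dimethyl-3,4-dihydroisochromene-6,8(7H)-dione
Conditions: HF·pyridine, pyridine, THF, 0 °C
Reagents that add atoms: none
Why: Fluoride-mediated desilylation under buffered, mildly acidic conditions, chosen because the tertiary α-ketol between two carbonyls could suffer retro-Claisen cleavage or α-ketol rearrangement under basic fluoride; C7 is not touched.

Step 8
Reactants: 16 (3R,7R)-7-hydroxy-3,7-dimethyl-3,4-dihydroisochromene-6,8(7H)-dione; 17 linoleoyl chloride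
Product: 18 (3R,7R)-3,7-dimethyl-6,8-dioxo-3,4,7,8-tetrahydro-6H-isochromen-7-yl (9Z,12Z)-octadeca-9,12-dienoate (target)
Conditions: DMAP (0.5 equiv), Et3N (2 equiv), CH2Cl2, 0 °C to rt, argon
Reagents that add atoms: linoleoyl chloride (17), CCCCC/C=C\C/C=C\CCCCCCCC(=O)Cl
Why: DMAP-catalysed acylation (nucleophilic catalysis) of the tertiary C7 alcohol with an acid chloride, a reaction type with precedent on 7-hydroxy azaphilone-type cores; no bond to C7 is broken, so its configuration is retained.

**Compound list**

1 | ethyl (S)-lactate | C[C@H](O)C(=O)OCC | starting material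
2 | chlorotriethylsilane | CC[Si](Cl)(CC)CC | starting material
3 | ethyl (2S)-2-[(triethylsilyl)oxy]propanoate | C[C@H](O[Si](CC)(CC)CC)C(=O)OCC | intermediate
4 | N,O-dimethylhydroxylamine hydrochloride | CNOC.Cl | starting material
5 | (2S)-N-methoxy-N-methyl-2-[(triethylsilyl)oxy]propanamide | C[C@H](O[Si](CC)(CC)CC)C(=O)N(C)OC | intermediate
6 | ethynylmagnesium bromide | C#C[Mg]Br | starting material
7 | (4S)-4-[(triethylsilyl)oxy]pent-1-yn-3-one | C[C@H](O[Si](CC)(CC)CC)C(=O)C#C | intermediate
8 | (R)-pent-4-yn-2-ol | C[C@@H](O)CC#C | starting material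
9 | (1E,4S)-1-[(2R)-pent-4-yn-2-yloxy]-4-[(triethylsilyl)oxy]pent-1-en-3-one | C[C@H](O[Si](CC)(CC)CC)C(=O)/C=C/O[C@H](C)CC#C | intermediate
10 | N-iodosuccinimide | O=C1CCC(=O)N1I | starting material
11 | (1Z,4S)-2-iodo-1-[(2R)-pent-4-yn-2-yloxy]-4-[(triethylsilyl)oxy]pent-1-en-3-one | C[C@H](O[Si](CC)(CC)CC)C(=O)/C(I)=C/O[C@H](C)CC#C | intermediate
12 | carbon monoxide | [C-]#[O+] | starting material
13 | alkenylpalladium iodide: (Z)-{(6R)-6-methyl-3-[(2S)-2-(triethylsilyloxy)propanoyl]-5,6-dihydro-4H-pyran-4-ylidene}methylpalladium iodide (bisphosphine on palladium not drawn) | C[C@H](O[Si](CC)(CC)CC)C(=O)C1=CO[C@H](C)C/C1=C/[Pd]I | intermediate (not isolated)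
14 | acylpalladium iodide: (Z)-{(6R)-6-methyl-3-[(2S)-2-(triethylsilyloxy)propanoyl]-5,6-dihydro-4H-pyran-4-ylidene}acetylpalladium iodide (bisphosphine on palladium not drawn) | C[C@H](O[Si](CC)(CC)CC)C(=O)C1=CO[C@H](C)C/C1=C/C(=O)[Pd]I | intermediate (not isolated)
15 | (3R,7R)-3,7-dimethyl-7-[(triethylsilyl)oxy]-3,4-dihydroisochromene-6,8(7H)-dione | CC[Si](CC)(CC)O[C@]1(C)C(=O)C=C2C[C@@H](C)OC=C2C1=O | intermediate
16 | (3R,7R)-7-hydroxy-3,7-dimethyl-3,4-dihydroisochromene-6,8(7H)-dione | O[C@]1(C)C(=O)C=C2C[C@@H](C)OC=C2C1=O | intermediate
17 | linoleoyl chloride, (9Z,12Z)-octadeca-9,12-dienoyl chloride | CCCCC/C=C\C/C=C\CCCCCCCC(=O)Cl | starting material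
18 | (3R,7R)-3,7-dimethyl-6,8-dioxo-3,4,7,8-tetrahydro-6H-isochromen-7-yl (9Z,12Z)-octadeca-9,12-dienoate | CCCCC/C=C\C/C=C\CCCCCCCC(=O)O[C@]1(C)C(=O)C=C2C[C@@H](C)OC=C2C1=O | target

**Step count and risks**

Total step count: 8. Longest linear sequence: 8 steps (1 to 18); the alkynol 8 and the acid chloride 17 are used as bought.

Steps most likely to fail:

Step 6 (proposed new method). What may go wrong: CO inserting into the first alkenylpalladium before the alkyne does, acylation of the enolate at oxygen instead of carbon, or poor facial selectivity at C7. The fallback uses known chemistry in two stages and sets out from 11. Cyclocarbopalladation with methoxycarbonylation (PdCl2(PPh3)2, CO 1 atm, MeOH, Et3N, DMF, 60 °C) should give the ring-B dienoate methyl (2Z)-[(6R)-6-methyl-3-{(2S)-2-[(triethylsilyl)oxy]propanoyl}-5,6-dihydro-4H-pyran-4-ylidene]acetate F1. Dieckmann condensation of F1 with LiN(SiMe3)2 in THF (−78 to 0 °C, acetic acid quench) should then close ring A to 15 together with its C7 epimer, (3R,7S)-3,7-dimethyl-7-[(triethylsilyl)oxy]-3,4-dihydroisochromene-6,8(7H)-dione F2. The two are diastereomers and would be separated by chromatography; the route is rejoined at 15.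

Step 5. What may go wrong: iodination at the terminal alkyne instead of the enol ether carbon, or erosion of the alkene geometry so that iodine ends up trans to O2. The fallback moves the iodination ahead of the alkynol and sets out from 7. Addition of dimethylamine (THF, 0 °C) should give the enaminone (1E,4S)-1-(dimethylamino)-4-[(triethylsilyl)oxy]pent-1-en-3-one F3. Iodine with Et3N in CH2Cl2, the standard α-iodination of enaminones, should give (1Z,4S)-1-(dimethylamino)-2-iodo-4-[(triethylsilyl)oxy]pent-1-en-3-one F4 with no alkyne present. Acid-promoted exchange of the dimethylamino group for alcohol 8 (camphorsulfonic acid, CH2Cl2) then comes back to the route at 11.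

Step 8. What may go wrong: incomplete acylation of the hindered tertiary alcohol, or base-induced retro-Claisen cleavage or α-ketol rearrangement of 16 during the slow acylation. The fallback avoids the free alcohol and basic conditions and sets out from 15: direct silyl ether-to-ester exchange with linoleoyl chloride 17 and catalytic ZnCl2 in MeCN should give 18 directly, so it also bypasses step 7. This fallback makes no new compound (F0).

**Further compounds**

F1 | step 6 | methyl (2Z)-[(6R)-6-methyl-3-{(2S)-2-[(triethylsilyl)oxy]propanoyl}-5,6-dihydro-4H-pyran-4-ylidene]acetate | C[C@H](O[Si](CC)(CC)CC)C(=O)C1=CO[C@H](C)C/C1=C/C(=O)OC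
F2 | step 6 | (3R,7S)-3,7-dimethyl-7-[(triethylsilyl)oxy]-3,4-dihydroisochromene-6,8(7H)-dione | CC[Si](CC)(CC)O[C@@]1(C)C(=O)C=C2C[C@@H](C)OC=C2C1=O
F3 | step 5 | (1E,4S)-1-(dimethylamino)-4-[(triethylsilyl)oxy]pent-1-en-3-one | C[C@H](O[Si](CC)(CC)CC)C(=O)/C=C/N(C)C
F4 | step 5 | (1Z,4S)-1-(dimethylamino)-2-iodo-4-[(triethylsilyl)oxy]pent-1-en-3-one | C[C@H](O[Si](CC)(CC)CC)C(=O)/C(I)=C/N(C)C
F0 | step 8 | none | none
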